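## Plan

1. Retrosynthetic cuts, in order: four O–Si bonds; C4–H (axial alcohol from oxan-4-one 17); then, in one operation, C5–C6, C2–C3 and O1–C2 of the oxane (giving exocyclic enol ether 14 and aldehydes 3 and 8); C4=C5 (methylenation of lactone 13); C2'–C3' and the lactone O–C4 bond; C3=C3' (cross-metathesis); C4'–C5' (allylation of 3).
2. Enabling feature: C4 is a latent ketone whose α-carbons C3 and C5 each bond to a carbon on O1 (C2, C6), and the C5' carbinol oxygen lies five atoms from C4 (C4–C3–C3'–C4'–C5'–O). O(C5')–C4 can therefore be closed as a temporary six-membered ring (δ-lactone, then 2-methylideneoxane).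
3. In that ring C5 is the only nucleophilic carbon. An ene reaction with 3 makes C5–C6 and moves the enol ether to C3=C4; Prins closure with 8 makes C2–C3 and O1–C2; hydrolysis opens the temporary ring to the C4 ketone and the C5' hydroxyl.
4. Forward ring order: temporary lactone ring (step 7), then the oxane ring (step 9, temporary ring opened in the same step).
5. Stereochemistry: C5' by Keck allylation; C3' by ligand-controlled rhodium conjugate addition; C6 by the chiral titanium ene catalyst; C2 and C3 by the chair Prins transition state (relayed from C6, enol ether geometry locked by the temporary ring); C4 by equatorial hydride delivery.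

Key step: step 9

Notation: Ar = 4-[(tert-butyldimethylsilyl)oxy]phenyl, TBS = tert-butyldimethylsilyl. Target locants: oxane O1, C2 (aryl), C3, C4 (OH), C5, C6; side chain on C3 = C1'–C7' (C3' attached, C5' carbinol).

Assumption: the ligand hands ((R)-BINOL in step 3, (S)-BINAP in step 7, the Re-face-selective hand of the titanium ligand in step 9) follow the accepted facial models; if a sense proves opposite, the antipodal ligand is used and nothing else changes.

## Route

Step 1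
Reactants: 1 methyl 3-(4-hydroxyphenyl)propanoate
Product: 2 methyl 3-Ar-propanoate
Conditions: TBSCl, imidazole, DMF, rt
Reagents that add atoms: tert-butyldimethylsilyl chloride, CC(C)(C)[Si](C)(C)Cl
Why: Silylation of the phenol gives a group that should survive hydride, organometallic and Lewis-acid steps and leaves with fluoride at the end.

Step 2
Reactants: 2 methyl 3-Ar-propanoate
Product: 3 3-Ar-propanal
Conditions: iBu2AlH (1.05 equiv), CH2Cl2, −78 °C; then MeOH, aq. potassium sodium tartrate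
Reagents that add atoms: none
Why: Partial ester reduction stops at the aldehyde because the tetrahedral aluminium hemiacetal is stable at −78 °C.

Step 3
Reactants: 3 3-Ar-propanal; 4 allyltributylstannane
Product: 5 (3S)-1-Ar-hex-5-en-3-ol
Conditions: Ti(OiPr)4 (10 mol%), (R)-BINOL (10 mol%), 4 Å MS, CH2Cl2, −20 °C; then aq. NaHCO3
Reagents that add atoms: none
Why: Keck asymmetric allylation; the (R)-BINOL–titanium Lewis acid should direct the allyl group to the Re face of the aldehyde, setting C5' as (S).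

Step 4
Reactants: 5 (3S)-1-Ar-hex-5-en-3-ol; 6 methyl acrylate
Product: 7 methyl (2E,5S)-7-Ar-5-hydroxyhept-2-enoate
Conditions: second-generation Hoveyda–Grubbs catalyst RuCl2(H2IMes)(=CH–C6H4-2-OiPr) (3 mol%), 6 (4 equiv), CH2Cl2, 40 °C
Reagents that add atoms: none
Why: Olefin cross-metathesis of a terminal alkene with an electron-poor acrylate is selective for the (E)-enoate and tolerates the free hydroxyl; the (E) geometry prevents premature lactonisation.

Step 5
Reactants: 8 4-[(tert-butyldimethylsilyl)oxy]benzaldehyde; 9 bis(4,4,5,5-tetramethyl-1,3,2-dioxaborolan-2-yl)methane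
Product: 10 2-[(E)-2-Ar-ethenyl]-4,4,5,5-tetramethyl-1,3,2-dioxaborolane
Conditions: LiTMP (1.2 equiv), THF, 0 °C; then 8, −78 °C to rt
Reagents that add atoms: none
Why: Boron-Wittig olefination; the α-boryl carbanion adds to the aldehyde and syn B–O elimination should give the trans alkenyl boronate.

Step 6
Reactants: 10 2-[(E)-2-Ar-ethenyl]-4,4,5,5-tetramethyl-1,3,2-dioxaborolane
Product: 11 [(E)-2-Ar-ethenyl]boronic acid
Conditions: NaIO4, NH4OAc, acetone/H2O, rt
Reagents that add atoms: water, O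
Why: Oxidative cleavage of the released pinacol by periodate drives the boronate hydrolysis under near-neutral conditions that leave the aryl silyl ether and the alkene untouched.

Step 7
Reactants: 7 methyl (2E,5S)-7-Ar-5-hydroxyhept-2-enoate; 11 [(E)-2-Ar-ethenyl]boronic acid
Product: 13 (4R,6S)-4-[(E)-2-Ar-ethenyl]-6-(2-Ar-ethyl)oxan-2-one (cis), via hydroxy ester 12 (not isolated)
Conditions: [Rh(OH)((S)-binap)]2 (2.5 mol%), 11 (2.5 equiv), dioxane/H2O 10:1, 50 °C; then PPTS (10 mol%), toluene, 60 °C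
Reagents that add atoms: none
Why: Hayashi–Miyaura rhodium-catalysed asymmetric 1,4-addition of an alkenylboronic acid to an (E)-enoate; the (S)-BINAP complex should deliver the alkenyl group to the α-Si face and set C3' (3R in 12) under ligand control, base-free so the aryl silyl ethers survive, and mild acid then closes the δ-lactone (4,6-cis).

Step 8
Reactants: 13 (4R,6S)-4-[(E)-2-Ar-ethenyl]-6-(2-Ar-ethyl)oxan-2-one
Product: 14 (4R,6S)-4-[(E)-2-Ar-ethenyl]-6-(2-Ar-ethyl)-2-methylideneoxane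
Conditions: Cp2TiMe2 (2.5 equiv), toluene, 70 °C, dark; filtration through basic Al2O3, used at once
Reagents that add atoms: dimethyltitanocene, C[Ti](C)(C1C=CC=C1)C1C=CC=C1
Why: Petasis methylenation of the lactone carbonyl via Cp2Ti=CH2 is non-acidic, so the exocyclic enol ether should not isomerise, and no stereocentre is touched.

Step 9
Reactants: 14 (4R,6S)-4-[(E)-2-Ar-ethenyl]-6-(2-Ar-ethyl)-2-methylideneoxane; 3 3-Ar-propanal; 8 4-[(tert-butyldimethylsilyl)oxy]benzaldehyde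
Product: 17 (2S,3R,6S)-2-Ar-6-(2-Ar-ethyl)-3-[(1E,3S,5S)-1,7-bis(Ar)-5-hydroxyhept-1-en-3-yl]oxan-4-one, via hydroxy enol ether 15 (not isolated), via fused oxocarbenium ion 16 (not isolated)
Conditions: 3 (1.0 equiv) added to 14 (1.1 equiv), Ti(OiPr)4 (5 mol%), Schiff base of 2-amino-2'-hydroxy-1,1'-binaphthyl and 3,5-di-tert-butylsalicylaldehyde (5 mol%, Re-face-selective hand), 3,5-di-tert-butylsalicylic acid (5 mol%), 2,6-di-tert-butyl-4-methylpyridine (0.2 equiv), Et2O, 0 °C; then CH2Cl2, 8 (1.5 equiv), BF3·OEt2 (1.5 equiv), −78 °C; then H2O/THF, PPTS (cat.), 0 °C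
Reagents that add atoms: water, O
Why: Proposed new method: enol ether 14 has allylic hydrogens only at ring C3, so a Lewis-acid-catalysed carbonyl-ene reaction with 3 (closest known type: titanium-catalysed asymmetric ene addition of 2-alkoxypropenes to aldehydes) should form C5–C6 and can only give the C3=C4 endocyclic enol ether 15 with a free C6 hydroxyl, the catalyst hand setting C6 (S) by Re-face attack. BF3-mediated condensation of that hydroxyl with 8 gives an aryl-stabilised oxocarbenium ion that C3 captures in a 6-endo-trig (enol-endo) Prins closure, forming C2–C3 and the oxane ring (closest known types: silyl enol ether Prins cyclisation of hydroxy silyl enol ethers and the Mukaiyama aldol–Prins cascade). A chair transition state with the (E)-oxocarbenium ion and the C6 chain equatorial gives 2,6-cis; because the temporary ring holds C3' trans to C5 across C3=C4, the side chain ends equatorial at C3 (2,3-trans), with attack anti to the styryl group on C3'. The ring-fused oxocarbenium ion 16 is hydrolysed on quench, which cleaves the temporary O–C4 bond and releases the C4 ketone and the C5' hydroxyl. The step needs C5 to react before C3, and O(C6) rather than O(C5') to take the benzylic carbon C2; the tether secures both, since C5 is the only nucleophilic carbon at the start and O(C5') stays an enol ether or oxocarbenium oxygen until the oxane is closed.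

Step 10
Reactants: 17 (2S,3R,6S)-2-Ar-6-(2-Ar-ethyl)-3-[(1E,3S,5S)-1,7-bis(Ar)-5-hydroxyhept-1-en-3-yl]oxan-4-one
Product: 18 (2S,3S,4S,6S)-2-Ar-6-(2-Ar-ethyl)-3-[(1E,3S,5S)-1,7-bis(Ar)-5-hydroxyhept-1-en-3-yl]oxan-4-ol
Conditions: LiBH(sec-Bu)3 (3 equiv), THF, −78 °C; then aq. NH4Cl
Reagents that add atoms: none
Why: The bulky trialkylborohydride should attack the chair oxan-4-one from the equatorial side, giving the axial C4 hydroxyl cis to the C3 side chain (4S), as in reductions of 2-substituted cyclohexanones; any hemiketal form of 17 reacts through the keto form.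

Step 11
Reactants: 18 (2S,3S,4S,6S)-2-Ar-6-(2-Ar-ethyl)-3-[(1E,3S,5S)-1,7-bis(Ar)-5-hydroxyhept-1-en-3-yl]oxan-4-ol
Product: 19 blepharocalyxin C, (2S,3S,4S,6S)-3-[(1E,3S,5S)-5-hydroxy-1,7-bis(4-hydroxyphenyl)hept-1-en-3-yl]-2-(4-hydroxyphenyl)-6-[2-(4-hydroxyphenyl)ethyl]oxan-4-ol
Conditions: Bu4NF (6 equiv), AcOH (6 equiv), THF, 0 °C to rt
Reagents that add atoms: none
Why: Fluoride cleaves the four aryl silyl ethers; buffering with acetic acid keeps the phenols protonated so that neither phenoxide-driven opening at C2 nor acid ionisation of the benzylic C2–O1 bond should occur.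

## Compound list

1 | methyl 3-(4-hydroxyphenyl)propanoate | COC(=O)CCc1ccc(O)cc1 | starting material
2 | methyl 3-{4-[(tert-butyldimethylsilyl)oxy]phenyl}propanoate | COC(=O)CCc1ccc(O[Si](C)(C)C(C)(C)C)cc1 | intermediate
3 | 3-{4-[(tert-butyldimethylsilyl)oxy]phenyl}propanal | O=CCCc1ccc(O[Si](C)(C)C(C)(C)C)cc1 | intermediate
4 | allyltributylstannane | C=CC[Sn](CCCC)(CCCC)CCCC | starting material
5 | (3S)-1-{4-[(tert-butyldimethylsilyl)oxy]phenyl}hex-5-en-3-ol | C=CC[C@@H](O)CCc1ccc(O[Si](C)(C)C(C)(C)C)cc1 | intermediate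
6 | methyl acrylate | C=CC(=O)OC | starting material
7 | methyl (2E,5S)-7-{4-[(tert-butyldimethylsilyl)oxy]phenyl}-5-hydroxyhept-2-enoate | COC(=O)/C=C/C[C@@H](O)CCc1ccc(O[Si](C)(C)C(C)(C)C)cc1 | intermediate
8 | 4-[(tert-butyldimethylsilyl)oxy]benzaldehyde | O=Cc1ccc(O[Si](C)(C)C(C)(C)C)cc1 | starting material
9 | bis(4,4,5,5-tetramethyl-1,3,2-dioxaborolan-2-yl)methane | CC1(C)OB(CB2OC(C)(C)C(C)(C)O2)OC1(C)C | starting material
10 | tert-butyldimethyl{4-[(E)-2-(4,4,5,5-tetramethyl-1,3,2-dioxaborolan-2-yl)ethenyl]phenoxy}silane | CC1(C)OB(/C=C/c2ccc(O[Si](C)(C)C(C)(C)C)cc2)OC1(C)C | intermediate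
11 | [(E)-2-{4-[(tert-butyldimethylsilyl)oxy]phenyl}ethenyl]boronic acid | OB(O)/C=C/c1ccc(O[Si](C)(C)C(C)(C)C)cc1 | intermediate
12 | methyl (3R,5S)-7-Ar-3-[(E)-2-Ar-ethenyl]-5-hydroxyheptanoate (not isolated) | COC(=O)C[C@H](/C=C/c1ccc(O[Si](C)(C)C(C)(C)C)cc1)C[C@@H](O)CCc1ccc(O[Si](C)(C)C(C)(C)C)cc1 | intermediate
13 | (4R,6S)-4-[(E)-2-Ar-ethenyl]-6-(2-Ar-ethyl)oxan-2-one (cis lactone) | O=C1C[C@H](/C=C/c2ccc(O[Si](C)(C)C(C)(C)C)cc2)C[C@H](CCc2ccc(O[Si](C)(C)C(C)(C)C)cc2)O1 | intermediate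
14 | (4R,6S)-4-[(E)-2-Ar-ethenyl]-6-(2-Ar-ethyl)-2-methylideneoxane | C=C1C[C@H](/C=C/c2ccc(O[Si](C)(C)C(C)(C)C)cc2)C[C@H](CCc2ccc(O[Si](C)(C)C(C)(C)C)cc2)O1 | intermediate
15 | (2S)-4-Ar-1-{(2S,4S)-2-(2-Ar-ethyl)-4-[(E)-2-Ar-ethenyl]-3,4-dihydro-2H-pyran-6-yl}butan-2-ol (not isolated) | O[C@@H](CCc1ccc(O[Si](C)(C)C(C)(C)C)cc1)CC1=C[C@H](/C=C/c2ccc(O[Si](C)(C)C(C)(C)C)cc2)C[C@H](CCc2ccc(O[Si](C)(C)C(C)(C)C)cc2)O1 | intermediate
16 | ring-fused oxocarbenium ion: oxane ring of 17 fused through C3–C4 to the six-membered ring of 14, with O(C5')=C4 cationic, as its hydroxytrifluoroborate (not isolated) | CC(C)(C)[Si](C)(C)Oc1ccc(/C=C/[C@@H]2C[C@H](CCc3ccc(O[Si](C)(C)C(C)(C)C)cc3)[O+]=C3C[C@H](CCc4ccc(O[Si](C)(C)C(C)(C)C)cc4)O[C@H](c4ccc(O[Si](C)(C)C(C)(C)C)cc4)[C@@H]23)cc1.O[B-](F)(F)F | intermediate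
17 | (2S,3R,6S)-2-Ar-6-(2-Ar-ethyl)-3-[(1E,3S,5S)-1,7-bis(Ar)-5-hydroxyhept-1-en-3-yl]oxan-4-one | CC(C)(C)[Si](C)(C)Oc1ccc(/C=C/[C@H](C[C@@H](O)CCc2ccc(O[Si](C)(C)C(C)(C)C)cc2)[C@@H]2[C@@H](c3ccc(O[Si](C)(C)C(C)(C)C)cc3)O[C@@H](CCc3ccc(O[Si](C)(C)C(C)(C)C)cc3)CC2=O)cc1 | intermediate
18 | (2S,3S,4S,6S)-2-Ar-6-(2-Ar-ethyl)-3-[(1E,3S,5S)-1,7-bis(Ar)-5-hydroxyhept-1-en-3-yl]oxan-4-ol | CC(C)(C)[Si](C)(C)Oc1ccc(/C=C/[C@H](C[C@@H](O)CCc2ccc(O[Si](C)(C)C(C)(C)C)cc2)[C@@H]2[C@@H](c3ccc(O[Si](C)(C)C(C)(C)C)cc3)O[C@@H](CCc3ccc(O[Si](C)(C)C(C)(C)C)cc3)C[C@@H]2O)cc1 | intermediate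
19 | blepharocalyxin C, (2S,3S,4S,6S)-3-[(1E,3S,5S)-5-hydroxy-1,7-bis(4-hydroxyphenyl)hept-1-en-3-yl]-2-(4-hydroxyphenyl)-6-[2-(4-hydroxyphenyl)ethyl]oxan-4-ol | Oc1ccc(/C=C/[C@H](C[C@@H](O)CCc2ccc(O)cc2)[C@@H]2[C@@H](c3ccc(O)cc3)O[C@@H](CCc3ccc(O)cc3)C[C@@H]2O)cc1 | target

## Step count and risks

Total step count: 11. Longest linear sequence: 9 steps (steps 1, 2, 3, 4, 7, 8, 9, 10, 11).

**1. Step 9 (proposed new method).** What may go wrong: a second ene addition of 15 to the aldehyde; acid-induced isomerisation or hydrolysis of the enol ethers before ring closure; weak face control at C6 when the enol ether is not used in excess; interception of the C2 cation by the styrene.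
Fallback with known reactions, setting out from 13 and coming back at 17: 13 is deprotonated (LDA, THF, −78 °C) and added to 8 to give the aldol lactone F1, a mixture at the two new centres. F1 is dehydrated (TsOH cat., toluene, 50 °C) to the (E)-benzylidene lactone F2, which already holds the C2–C3 bond. MeLi (1.05 equiv, THF, −78 °C, then Et3SiCl on warming) opens the lactone to the triethylsilyl-protected methyl enone F3. A diisopinocampheylboron aldol reaction ((Ipc)2BCl of the Re-face-selective hand, Et3N, Et2O, −78 °C) with 3 forms C5–C6 and gives the hydroxy enone F4. Oxa-Michael closure (DBU cat., CH2Cl2) gives the 2,6-cis oxanone F5 with C3 equatorial, and PPTS in MeOH removes the triethylsilyl group to return 17.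

**2. Step 7.** What may go wrong: slow insertion of the enoate with competing protodeboronation of 11, or weak ligand control beside the free hydroxyl, leading to the trans lactone.
Fallback, setting out from 5 and 11 and coming back at 13: 5 is cross-metathesised with (4S)-3-acryloyl-4-phenyl-1,3-oxazolidin-2-one (same ruthenium catalyst as step 4) to the hydroxy enimide F6. 11 is converted with N-iodosuccinimide (MeCN) into the (E)-vinyl iodide F7 with retention, and then (t-BuLi, then MgBr2·OEt2) into the vinylmagnesium bromide F8. Addition of F8 with CuBr·SMe2 to F6 (hydroxyl first deprotonated with iPrMgCl) should occur anti to the phenyl group of the chelated s-cis imide and give adduct F9 with the (3R) centre. PPTS in toluene lactonises F9 to 13 with release of the auxiliary.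

**3. Step 8.** What may go wrong: isomerisation of the exocyclic enol ether to the endocyclic 6-methyl isomer or its hydrolysis during isolation, and incomplete methylenation.
Fallback, setting out from 13 and coming back at 14: reduction (iBu2AlH, CH2Cl2, −78 °C) gives lactol F10. Colvin homologation with lithiated trimethylsilyldiazomethane (THF, −78 °C to rt) gives alkynol F11. A La[N(SiMe3)2]3-catalysed 6-exo-dig hydroalkoxylation (toluene, 60 °C) then gives 14 as a solution that is taken directly into step 9.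

## Further compounds

F1 | step 9 | (4S,6S)-3-[hydroxy(Ar)methyl]-4-[(E)-2-Ar-ethenyl]-6-(2-Ar-ethyl)oxan-2-one (mixture at C3 and the carbinol carbon) | O=C1C(C(O)c2ccc(O[Si](C)(C)C(C)(C)C)cc2)[C@H](/C=C/c2ccc(O[Si](C)(C)C(C)(C)C)cc2)C[C@H](CCc2ccc(O[Si](C)(C)C(C)(C)C)cc2)O1
F2 | step 9 | (3E,4S,6S)-3-(Ar-methylidene)-4-[(E)-2-Ar-ethenyl]-6-(2-Ar-ethyl)oxan-2-one | O=C1/C(=C/c2ccc(O[Si](C)(C)C(C)(C)C)cc2)[C@H](/C=C/c2ccc(O[Si](C)(C)C(C)(C)C)cc2)C[C@H](CCc2ccc(O[Si](C)(C)C(C)(C)C)cc2)O1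
F3 | step 9 | (3E,4S,6S)-8-Ar-3-(Ar-methylidene)-4-[(E)-2-Ar-ethenyl]-6-[(triethylsilyl)oxy]octan-2-one | CC(=O)/C(=C/c1ccc(O[Si](C)(C)C(C)(C)C)cc1)[C@H](/C=C/c1ccc(O[Si](C)(C)C(C)(C)C)cc1)C[C@@H](O[Si](CC)(CC)CC)CCc1ccc(O[Si](C)(C)C(C)(C)C)cc1
F4 | step 9 | (3S,6E,7S,9S)-1,11-bis(Ar)-6-(Ar-methylidene)-7-[(E)-2-Ar-ethenyl]-3-hydroxy-9-[(triethylsilyl)oxy]undecan-5-one | O[C@@H](CCc1ccc(O[Si](C)(C)C(C)(C)C)cc1)CC(=O)/C(=C/c1ccc(O[Si](C)(C)C(C)(C)C)cc1)[C@H](/C=C/c1ccc(O[Si](C)(C)C(C)(C)C)cc1)C[C@@H](O[Si](CC)(CC)CC)CCc1ccc(O[Si](C)(C)C(C)(C)C)cc1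
F5 | step 9 | (2S,3R,6S)-2-Ar-6-(2-Ar-ethyl)-3-{(1E,3S,5S)-1,7-bis(Ar)-5-[(triethylsilyl)oxy]hept-1-en-3-yl}oxan-4-one | CC(C)(C)[Si](C)(C)Oc1ccc(/C=C/[C@H](C[C@@H](O[Si](CC)(CC)CC)CCc2ccc(O[Si](C)(C)C(C)(C)C)cc2)[C@@H]2[C@@H](c3ccc(O[Si](C)(C)C(C)(C)C)cc3)O[C@@H](CCc3ccc(O[Si](C)(C)C(C)(C)C)cc3)CC2=O)cc1
F6 | step 7 | (4S)-3-[(2E,5S)-7-Ar-5-hydroxyhept-2-enoyl]-4-phenyl-1,3-oxazolidin-2-one | O=C1OC[C@H](c2ccccc2)N1C(=O)/C=C/C[C@@H](O)CCc1ccc(O[Si](C)(C)C(C)(C)C)cc1
F7 | step 7 | tert-butyl{4-[(E)-2-iodoethenyl]phenoxy}dimethylsilane | I/C=C/c1ccc(O[Si](C)(C)C(C)(C)C)cc1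
F8 | step 7 | [(E)-2-Ar-ethenyl]magnesium bromide | Br[Mg]/C=C/c1ccc(O[Si](C)(C)C(C)(C)C)cc1
F9 | step 7 | (4S)-3-{(3R,5S)-7-Ar-3-[(E)-2-Ar-ethenyl]-5-hydroxyheptanoyl}-4-phenyl-1,3-oxazolidin-2-one | O=C1OC[C@H](c2ccccc2)N1C(=O)C[C@H](/C=C/c1ccc(O[Si](C)(C)C(C)(C)C)cc1)C[C@@H](O)CCc1ccc(O[Si](C)(C)C(C)(C)C)cc1
F10 | step 8 | (4R,6S)-4-[(E)-2-Ar-ethenyl]-6-(2-Ar-ethyl)oxan-2-ol (anomer mixture) | OC1C[C@H](/C=C/c2ccc(O[Si](C)(C)C(C)(C)C)cc2)C[C@H](CCc2ccc(O[Si](C)(C)C(C)(C)C)cc2)O1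
F11 | step 8 | (3S,5S)-1-Ar-5-[(E)-2-Ar-ethenyl]oct-7-yn-3-ol | C#CC[C@H](/C=C/c1ccc(O[Si](C)(C)C(C)(C)C)cc1)C[C@@H](O)CCc1ccc(O[Si](C)(C)C(C)(C)C)cc1
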